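**Remark:** ethers 4 and 29 and alcohol 26 may form as mixtures of C4 epimers. Both epimers ionise to the same cation, so each is drawn as the epimer expected to predominate. Units are counted from the catechin end (unit 1) to the terminal epicatechin (unit 4).

## The problem

Compound 32 is a linear tetramer of flavan-3-ols. A catechin unit (unit 1) is bonded from C4 to C6 of an epicatechin (unit 2), whose C4 is bonded to C8 of a second epicatechin (unit 3), whose C4 is bonded to C8 of a terminal epicatechin (unit 4). There are eleven stereocentres: C2 and C3 of every unit and C4 of units 1 to 3, each C4 substituent being trans to the oxygen on C3 (4α in unit 1, 4β in units 2 and 3). The C2/C3 pairs of units 1, 3 and 4 are those of (+)-catechin and (−)-epicatechin, and in each the C3 oxygen can steer a nucleophile to the opposite face of a C4 cation. The cis C2/C3 pair of unit 2 and the 4→6 bond joining it to unit 1 cannot be taken from the chiral pool. The 4→6 bond is the real obstacle, because a flavan nucleophile is attacked at C8 much faster than at C6, so direct cationic coupling gives the wrong constitutional isomer. The molecule tolerates little: interflavan bonds revert under acid, the oxygenated rings oxidise easily and are themselves nucleophiles toward any C4 cation, and a 2,3-cis ring with a C4 carbonyl epimerises at C3 or opens at O1–C2 under base. The feature that permits the key step lies in ring A of unit 2. O1 sits on C8a and C4 on the neighbouring C4a, C4a is flanked by the C5 oxygen, and C8a is para to C6. An aryne across C4a–C8a on a ring that already carries unit 1 can therefore accept O1 and C4 in one operation with the 4→6 pattern already decided.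

## Retrosynthesis

**Global deprotection.** Every oxygen that needs cover is carried as a benzyl ether, so 32 is traced to 31, in which the C3 hydroxyls of units 3 and 4 stay free. One protecting group means one final operation, hydrogenolysis, which is neutral and spares the interflavan bonds; silyl or acyl cover would require fluoride or base on the free polyphenol. The forward step must remove eighteen groups without reducing the rings.

**Bond C4(unit 2)–C8(unit 3).** Tetramer 31 is cut in the middle into flavan-4-ol 26 (units 1 and 2) and dimer 30 (units 3 and 4). This is the interflavan bond to cut last. The 4→6 bond cannot be formed regioselectively by cation capture, and a cut between units 3 and 4 would require a trimer electrophile. The halves are of equal size, and only C4 of unit 2 remains to be set. The forward Friedel–Crafts alkylation must reach C8 of the upper unit of 30 from the face trans to the C3 benzyloxy group.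

**Ring C of unit 2.** The hydroxyl of 26 is traced to the ketone of 25, since a C4 carbonyl is what an acyl transfer leaves behind. Ketone 25 is cut at O1–C8a and C4a–C4 of unit 2, which removes ring C and leaves aryne 24 (from silyl triflate 15) and silyl ether 23 of a syn α-benzyloxy-β-hydroxy ester. The neighbouring cuts are worse. Cleaving C4(unit 1)–C6(unit 2) returns to a cation capture that prefers C8. Cleaving O1–C2 or C2–C3 leaves the cis C2/C3 pair to be made on a large molecule. In the chosen cut both stereocentres of the new ring arrive in a small acyclic ester, the para relationship of unit 1 and the triflate in 15 fixes the 4→6 pattern, and the C5 benzyloxy group beside the triple bond decides which aryne carbon takes oxygen. The forward reaction must add the alkoxide at C8a, capture the ester at C4a, and leave C3 of the cis ketone untouched.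

**The ester.** Silyl ether 23 comes from alcohol 22, and 22 from aldol adduct 21 by exchange of the auxiliary for methoxide. Cutting C2–C3 of 21 gives glycolyl imide 18 and aldehyde 19; 18 comes from oxazolidinone 16 and acid chloride 17. The aldol cut is preferred to dihydroxylation of a cinnamate because it places the benzyl group on the α oxygen from the start, whereas the diol route would need two secondary hydroxyls to be told apart. The forward aldol must give the syn (2S,3R) isomer.

**The aryne precursor.** Triflate 15 is traced to phenol 14, this to carbamate 13, and removal of the silyl group gives carbamate 10, made from phenol 9. The carbamate is the one oxygen substituent that can direct a base to its ortho position in the presence of seven benzyl ethers and three other oxygenated rings, and it is exchanged for triflate in one flask. The two positions ortho to the carbamate are equivalent, so only selectivity between rings is required.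

**The para oxygen.** Phenol 9 differs from triol 6 by two benzyl groups on the hydroxyls next to unit 1. The three hydroxyls of 6 are distinguished by their steric surroundings: the para one is silylated (7), the two flanking ones are benzylated (8), and the silyl group is removed. These three steps are the price of the next cut.

**Bond C4(unit 1)–aryl.** Triol 6 is cut into C4 ether 4 and phloroglucinol 5. A nucleophile already differentiated at one oxygen would save steps but would offer the cation two kinds of ring carbon, and the wanted one (between two ether oxygens) is the less reactive; 5 has only one kind. Ether 4 comes from pentabenzyl ether 3 by oxidation at C4, and 3 via 2 from (+)-catechin 1, which supplies C2 and C3 of unit 1. The capture must occur trans to the C3 benzyloxy group.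

**The lower dimer.** Dimer 30 is cut at its interflavan bond into C4 ether 29 and tetrabenzyl ether 28, both from (−)-epicatechin 27, which supplies C2 and C3 of units 3 and 4.

## Roads not taken

**Alternative 1:** The cut runs through C4–C4a of both unit 3 and unit 4. In the forward direction a Lewis acid would open two epoxides held on one open-chain bis(aryl ether). Each ring A attacks its own epoxide through the ortho carbon, both C rings close together, and the epoxide oxygens appear as the two free C3 hydroxyls of A1, which is the same compound as dimer 30.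

- Merits: two rings and two C–C bonds in one step, independence from the supply of (−)-epicatechin, and free choice of substitution in units 3 and 4.
- Weak points for this target:
  - The open-chain substrate hides much effort: two benzylic aryl-ether carbons and two epoxides must each be set by a separate asymmetric step.
  - The benzylic O1–C2 ether bonds next to an electron-rich ring B can ionise under the Lewis acid, with loss of C2 configuration.
  - At the terminal epoxide of the unit 4 half, six-membered closure at the primary carbon competes with five-membered closure.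
  - The product is the half of 32 that the chiral pool supplies with four of its five stereocentres ready-made.
- Comparison: in ring-forming power per step this road is better than the three-step passage from 27 to 30 used here, which also has to suppress oligomerisation with an excess of 28. The chosen plan sets against this that its new chemistry is spent on the 4→6-linked unit 2, which Alternative 1 leaves untouched.

**Alternative 2:** Unit 2 is cut at C3–C4 and at O1–C2, with C2 taken to the acid oxidation level. Forward, an ortho-quinone methide formed on ring A of unit 2 (carrying unit 1 at C6 and C8 of unit 3 on the exocyclic carbon) would be intercepted by a chiral catalyst-bound two-carbon enolate bearing the C3 benzyloxy group. The formal [4+2] annulation forms C3–C4 and the lactone bond and gives dihydrocoumarin A2.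

- Merits: carbene-catalysed enolate annulation of ortho-quinone methides is an established reaction class, which the key step of the present plan is not. C3 and C4 are set together under catalyst control. The two halves are joined before ring C is made, so no acid-mediated coupling of two dimers is needed; that coupling is the weakest operation after the key step in the adopted route.
- Weak points:
  - A2 lacks ring B of unit 2 and has a carbonyl where C2 should be. An aryl nucleophile must be added to the lactone of a fully assembled tetramer and the lactol reduced cis to C3, under Lewis-acidic conditions that both interflavan bonds must survive.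
  - The quinone methide precursor is a heavily ortho-substituted diarylmethane joining two dimers, so the regiochemical problem at C8 of unit 3 is moved rather than solved.
  - The catalyst must overrule three resident flavan units.
- Comparison: the chosen plan sets against this that 25 arrives with ring B, C2 and C3 in place, three steps from 32.

**Alternative 3:** The cut is the O1–C2 bond of unit 3. Forward, mild acid would let the ring A phenol open a cis epoxide at its benzylic carbon with inversion. Ring C of unit 3 closes, the epoxide oxygen becomes the free C3 hydroxyl, and A3 results.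

- Merits: this is the most conservative idea. Phenol–epoxide cyclisation to flavan-3-ols is known chemistry, the benzylic carbon is activated for six-membered closure, and C2 and C3 come from one asymmetric epoxidation.
- Weak points:
  - The epoxide must sit on a chain whose C4 already carries ring A of unit 3 and C8 of unit 4 in defined configuration. A cis alkene of that kind, and its face-selective epoxidation next to a diarylmethine centre, are harder to secure than the problem they replace.
  - The electron-rich ring B gives the opening carbocation character, so inversion, and with it the 2,3-cis relationship, may erode.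
  - The ring that is built again belongs to the lower dimer, which is bought as 27.
- Comparison: on reliability of the key reaction this road is better than the aryne annulation. The chosen plan answers with convergence, with the stereocentres of units 3 and 4 taken from 27 unchanged, and with a key step aimed at the one bond pattern that no known coupling delivers selectively.

Key step: step 15

## Route

Step 1
Reactants: 1 (+)-catechin
Product: 2 5,7,3',4'-tetra-O-benzyl-(+)-catechin
Conditions: BnBr, K2CO3, DMF, 0 °C to rt
Reagents that add atoms: benzyl bromide, BrCc1ccccc1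
Why: Williamson etherification of the four phenols; K2CO3 does not deprotonate the aliphatic 3-OH and no stereocentre is touched.

Step 2
Reactants: 2 5,7,3',4'-tetra-O-benzyl-(+)-catechin
Product: 3 3,5,7,3',4'-penta-O-benzyl-(+)-catechin
Conditions: NaH, BnBr, DMF, 0 °C to rt
Reagents that add atoms: benzyl bromide, BrCc1ccccc1
Why: Williamson benzylation of the secondary alkoxide; the 3-O-benzyl group later keeps this oxygen from competing as an aryne nucleophile and shields the β face of the C4 cation.

Step 3
Reactants: 3 3,5,7,3',4'-penta-O-benzyl-(+)-catechin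
Product: 4 (2R,3S,4S)-3,5,7,3',4'-pentakis(benzyloxy)-4-(2-ethoxyethoxy)flavan (4β ether)
Conditions: DDQ, 2-ethoxyethanol, CH2Cl2, rt
Reagents that add atoms: 2-ethoxyethanol, CCOCCO
Why: benzylic oxidation by hydride abstraction at C4, which is activated by the ortho and para oxygens of ring A, and capture of the cation by the alcohol; either C4 epimer serves in the next step.

Step 4
Reactants: 4 (2R,3S,4S)-3,5,7,3',4'-pentakis(benzyloxy)-4-(2-ethoxyethoxy)flavan; 5 phloroglucinol
Product: 6 penta-O-benzylcatechin-(4α→2)-phloroglucinol [(2R,3S)-3,5,7,3',4'-pentakis(benzyloxy)-4α-(2,4,6-trihydroxyphenyl)flavan; 3,4-trans]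
Conditions: 5 (5 equiv), BF3·OEt2, THF/CH2Cl2, −78 to 0 °C
Reagents that add atoms: none
Why: Friedel–Crafts alkylation through the C4 cation; the three ring carbons of 5 are equivalent, so no regiochemical question arises, and attack anti to the C3 benzyloxy group sets C4 as 4α (3,4-trans); the excess of 5 suppresses double alkylation.

Step 5
Reactants: 6 penta-O-benzylcatechin-(4α→2)-phloroglucinol
Product: 7 para-silyl ether [(2R,3S)-3,5,7,3',4'-pentakis(benzyloxy)-4α-[2,6-dihydroxy-4-(triisopropylsilyloxy)phenyl]flavan]
Conditions: TIPSCl (1.05 equiv), imidazole, DMF, 0 °C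
Reagents that add atoms: triisopropylsilyl chloride, CC(C)[Si](Cl)(C(C)C)C(C)C
Why: sterically controlled silylation; the para hydroxyl has two hydrogen neighbours, whereas each ortho hydroxyl is pressed against the branched flavanyl carbon, so the bulky chloride should select the para oxygen.

Step 6
Reactants: 7 para-silyl ether
Product: 8 dibenzyl silyl ether [(2R,3S)-3,5,7,3',4'-pentakis(benzyloxy)-4α-[2,6-bis(benzyloxy)-4-(triisopropylsilyloxy)phenyl]flavan]
Conditions: BnBr, K2CO3, DMF, rt
Reagents that add atoms: benzyl bromide, BrCc1ccccc1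
Why: Williamson etherification of the two remaining phenols; an aryl triisopropylsilyl ether withstands K2CO3 at room temperature.

Step 7
Reactants: 8 dibenzyl silyl ether
Product: 9 phenol [3,5-bis(benzyloxy)-4-(penta-O-benzylcatechin-4α-yl)phenol]
Conditions: TBAF, AcOH, THF, 0 °C
Reagents that add atoms: none
Why: fluoride cleavage of the aryl silyl ether; acetic acid buffers the phenoxide.

Step 8
Reactants: 9 phenol
Product: 10 carbamate [3,5-bis(benzyloxy)-4-(penta-O-benzylcatechin-4α-yl)phenyl N-isopropylcarbamate]
Conditions: i-PrNCO, Et3N (cat.), CH2Cl2, rt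
Reagents that add atoms: isopropyl isocyanate, CC(C)N=C=O
Why: base-catalysed addition of the single free phenol to the isocyanate installs a directing group that is later removable under mild base.

Step 9
Reactants: 10 carbamate
Product: 13 ortho-silyl carbamate [3,5-bis(benzyloxy)-4-(penta-O-benzylcatechin-4α-yl)-2-(trimethylsilyl)phenyl N-isopropylcarbamate], via N-silyl carbamate 11 (not isolated), via C-silylated N-silyl carbamate 12 (not isolated)
Conditions: TBSOTf, TMEDA, Et2O, 0 °C to rt; n-BuLi, TMEDA, −78 °C; TMSCl, −78 °C to rt; aq. NaHSO4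
Reagents that add atoms: chlorotrimethylsilane, C[Si](C)(C)Cl
Why: directed ortho-metalation; the carbamate N–H is silylated in the flask, the complexed base then lithiates the position between the carbamate and the benzyloxy group (the two such positions are equivalent), the aryllithium is silylated, and the N–Si bond is hydrolysed on work-up.

Step 10
Reactants: 13 ortho-silyl carbamate
Product: 15 silyl triflate [3,5-bis(benzyloxy)-4-(penta-O-benzylcatechin-4α-yl)-2-(trimethylsilyl)phenyl trifluoromethanesulfonate], via silylphenol 14 (not isolated)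
Conditions: DBU, Et2NH, MeCN/THF, 40 °C; then PhNTf2, rt
Reagents that add atoms: N-phenylbis(trifluoromethanesulfonimide), O=S(=O)(N(c1ccccc1)S(=O)(=O)C(F)(F)F)C(F)(F)F
Why: E1cB cleavage of the N-monoalkyl carbamate, with the isocyanate taken up by diethylamine as a urea, followed by triflation of the phenoxide in the same flask; this is the standard end of the carbamate route to ortho-silylaryl triflates.

Step 11
Reactants: 16 (S)-4-benzyl-2-oxazolidinone; 17 benzyloxyacetyl chloride
Product: 18 (S)-4-benzyl-3-(benzyloxyacetyl)oxazolidin-2-one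
Conditions: n-BuLi, THF, −78 °C; then 17, −78 to 0 °C
Reagents that add atoms: none
Why: N-acylation of the lithiated oxazolidinone.

Step 12
Reactants: 18 (S)-4-benzyl-3-(benzyloxyacetyl)oxazolidin-2-one; 19 3,4-bis(benzyloxy)benzaldehyde
Product: 21 aldol adduct [(S)-4-benzyl-3-[(2S,3R)-2-benzyloxy-3-[3,4-bis(benzyloxy)phenyl]-3-hydroxypropanoyl]oxazolidin-2-one], via boron enolate 20 (not isolated)
Conditions: Bu2BOTf, Et3N, CH2Cl2, −78 to 0 °C; 19, −78 to 0 °C; pH 7 buffer, MeOH, H2O2
Reagents that add atoms: none
Why: Evans syn aldol; the (Z)-boron enolate reacts through a Zimmerman–Traxler chair on the face away from the auxiliary benzyl group, which sets both new stereocentres as the syn (2S,3R) pair.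

Step 13
Reactants: 21 aldol adduct
Product: 22 methyl (2S,3R)-2-benzyloxy-3-[3,4-bis(benzyloxy)phenyl]-3-hydroxypropanoate
Conditions: MeMgBr, MeOH, CH2Cl2, 0 °C
Reagents that add atoms: methanol, CO
Why: transesterification with bromomagnesium methoxide at the exocyclic carbonyl, assisted by chelation to the β-hydroxyl; the mild conditions should avoid retro-aldol cleavage and α-epimerisation, and the auxiliary is recovered.

Step 14
Reactants: 22 methyl (2S,3R)-2-benzyloxy-3-[3,4-bis(benzyloxy)phenyl]-3-hydroxypropanoate
Product: 23 methyl (2S,3R)-2-benzyloxy-3-[3,4-bis(benzyloxy)phenyl]-3-(trimethylsilyloxy)propanoate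
Conditions: TMSCl, imidazole, CH2Cl2, 0 °C; non-aqueous filtration
Reagents that add atoms: chlorotrimethylsilane, C[Si](C)(C)Cl
Why: silylation of the secondary alcohol; the silyl ether stores the alkoxide in neutral form until fluoride releases it in the key step.

Step 15
Reactants: 15 silyl triflate; 23 methyl (2S,3R)-2-benzyloxy-3-[3,4-bis(benzyloxy)phenyl]-3-(trimethylsilyloxy)propanoate
Product: 25 penta-O-benzylcatechin-(4α→6)-[(2R,3S)-3,5,7,3',4'-pentakis(benzyloxy)-2,3-cis-flavan-4-one], via aryne 24 (not isolated)
Conditions: CsF, 18-crown-6, THF, −20 to 0 °C; AcOH, pH 7 buffer, −20 °C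
Reagents that add atoms: none
Why: Proposed new method: fluoride removes the trimethylsilyl group of 15 with loss of triflate to give aryne 24 and frees the alkoxide of 23 from its silyl ether; the alkoxide adds to the aryne carbon remote from the flanking C5 benzyloxy group (the future C8a), forming O1–C8a and leaving an aryl anion at C4a that the adjacent C–O bond stabilises inductively. The anion attacks the ester carbonyl through a six-membered transition state (6-exo-trig), forming C4a–C4 and closing ring C, and the tetrahedral intermediate expels methoxide. The closest known reaction type is the fluoride-triggered annulation of arynes with salicylate esters to xanthones (O-arylation followed by acyl capture by the aryl anion); an aliphatic β-alkoxy ester has not been used in it. No new stereocentre is formed and no bond to C2 or C3 is broken, so the syn (2S,3R) pattern of 23 becomes the 2,3-cis ring of unit 2, and the 4→6 linkage is fixed because unit 1 sits para to the triflate carbon of 15. The selectivity required is regiochemical (oxygen to C8a, acyl carbon to C4a) and is secured by the polarisation that the C5 benzyloxy group imposes on the neighbouring triple bond. The silyl ether replaces a preformed sodium alkoxide so that expelled methoxide is absorbed as methoxytrimethylsilane, releasing the next alkoxide, and no stoichiometric base is left to epimerise C3 or open O1–C2 of the cis ketone. A cold, short reaction and a buffered acidic quench serve the same purpose.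

Step 16
Reactants: 25 penta-O-benzylcatechin-(4α→6)-[(2R,3S)-3,5,7,3',4'-pentakis(benzyloxy)-2,3-cis-flavan-4-one]
Product: 26 penta-O-benzylcatechin-(4α→6)-[3,5,7,3',4'-pentakis(benzyloxy)-2,3-cis-3,4-cis-flavan-4-ol]
Conditions: NaBH4, CeCl3·7H2O, THF/MeOH, −40 to 0 °C
Reagents that add atoms: none
Why: Luche-type 1,2-reduction of the aryl ketone under weakly basic conditions that should spare C3; hydride is expected anti to the axial 3-benzyloxy group (3,4-cis alcohol), but the C4 configuration is lost in step 20 and does not matter.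

Step 17
Reactants: 27 (−)-epicatechin
Product: 28 5,7,3',4'-tetra-O-benzyl-(−)-epicatechin
Conditions: BnBr, K2CO3, DMF, 0 °C to rt
Reagents that add atoms: benzyl bromide, BrCc1ccccc1
Why: Williamson etherification of the four phenols, as in step 1; 28 serves both as precursor of 29 and as nucleophile in step 19.

Step 18
Reactants: 28 5,7,3',4'-tetra-O-benzyl-(−)-epicatechin
Product: 29 (2R,3R,4S)-5,7,3',4'-tetrakis(benzyloxy)-4-(2-ethoxyethoxy)flavan-3-ol (4β ether; 3,4-trans)
Conditions: DDQ, 2-ethoxyethanol, CH2Cl2, rt
Reagents that add atoms: 2-ethoxyethanol, CCOCCO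
Why: benzylic oxidation at C4 as in step 3; the alcohol enters on the β face, away from the cis C2 aryl and C3 hydroxyl groups.

Step 19
Reactants: 29 (2R,3R,4S)-5,7,3',4'-tetrakis(benzyloxy)-4-(2-ethoxyethoxy)flavan-3-ol; 28 5,7,3',4'-tetra-O-benzyl-(−)-epicatechin
Product: 30 5,7,3',4'-tetra-O-benzylepicatechin-(4β→8)-5,7,3',4'-tetra-O-benzylepicatechin
Conditions: 28 (4 equiv), TMSOTf (cat.), CH2Cl2, −78 °C
Reagents that add atoms: none
Why: Friedel–Crafts alkylation through the C4 cation of 29; C8 of 28 is its most nucleophilic position and attack anti to the C2 aryl and C3 hydroxyl groups sets C4 as 4β; the excess of 28 limits further oligomerisation.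

Step 20
Reactants: 26 penta-O-benzylcatechin-(4α→6)-[3,5,7,3',4'-pentakis(benzyloxy)-2,3-cis-3,4-cis-flavan-4-ol]; 30 5,7,3',4'-tetra-O-benzylepicatechin-(4β→8)-5,7,3',4'-tetra-O-benzylepicatechin
Product: 31 octadeca-O-benzyl tetramer
Conditions: 30 (4 equiv), TMSOTf (0.3 equiv), 4 Å molecular sieves, CH2Cl2, −78 to −40 °C; Et3N
Reagents that add atoms: none
Why: dehydrative Friedel–Crafts alkylation; the C4 cation of unit 2 is stabilised by three ring A oxygens and is attacked anti to the C3 benzyloxy and C2 aryl groups (4β, 3,4-trans) by C8 of the upper unit of 30, the most nucleophilic position of the dimer.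

Step 21
Reactants: 31 octadeca-O-benzyl tetramer
Product: 32 CNP0228086.1
Conditions: H2 (1 atm), Pd(OH)2/C, THF/MeOH/H2O, rt
Reagents that add atoms: none
Why: hydrogenolysis of the eighteen benzyl ethers under neutral conditions that leave interflavan bonds and stereocentres untouched.

## Compound list

1 | (+)-catechin | O[C@H]1Cc2c(O)cc(O)cc2O[C@@H]1c1ccc(O)c(O)c1 | starting material
2 | 5,7,3',4'-tetra-O-benzyl-(+)-catechin | c9ccccc9COc1cc(OCc9ccccc9)c2c(c1)O[C@H](c8ccc(OCc9ccccc9)c(OCc9ccccc9)c8)[C@@H](O)C2 | intermediate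
3 | 3,5,7,3',4'-penta-O-benzyl-(+)-catechin | c9ccccc9COc1cc(OCc9ccccc9)c2c(c1)O[C@H](c8ccc(OCc9ccccc9)c(OCc9ccccc9)c8)[C@@H](OCc9ccccc9)C2 | intermediate
4 | (2R,3S,4S)-3,5,7,3',4'-pentakis(benzyloxy)-4-(2-ethoxyethoxy)flavan (4β ether) | c9ccccc9COc1cc(OCc9ccccc9)c2c(c1)O[C@H](c8ccc(OCc9ccccc9)c(OCc9ccccc9)c8)[C@@H](OCc9ccccc9)[C@H]2OCCOCC | intermediate
5 | phloroglucinol | Oc1cc(O)cc(O)c1 | starting material
6 | penta-O-benzylcatechin-(4α→2)-phloroglucinol | c9ccccc9COc1cc(OCc9ccccc9)c2c(c1)O[C@H](c8ccc(OCc9ccccc9)c(OCc9ccccc9)c8)[C@@H](OCc9ccccc9)[C@@H]2c1c(O)cc(O)cc1O | intermediate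
7 | para-silyl ether: 4α-[2,6-dihydroxy-4-(triisopropylsilyloxy)phenyl]-penta-O-benzylcatechin | c9ccccc9COc1cc(OCc9ccccc9)c2c(c1)O[C@H](c8ccc(OCc9ccccc9)c(OCc9ccccc9)c8)[C@@H](OCc9ccccc9)[C@@H]2c1c(O)cc(O[Si](C(C)C)(C(C)C)C(C)C)cc1O | intermediate
8 | dibenzyl silyl ether: 4α-[2,6-bis(benzyloxy)-4-(triisopropylsilyloxy)phenyl]-penta-O-benzylcatechin | c9ccccc9COc1cc(OCc9ccccc9)c2c(c1)O[C@H](c8ccc(OCc9ccccc9)c(OCc9ccccc9)c8)[C@@H](OCc9ccccc9)[C@@H]2c1c(OCc9ccccc9)cc(O[Si](C(C)C)(C(C)C)C(C)C)cc1OCc9ccccc9 | intermediate
9 | 3,5-bis(benzyloxy)-4-(penta-O-benzylcatechin-4α-yl)phenol | c9ccccc9COc1cc(OCc9ccccc9)c2c(c1)O[C@H](c8ccc(OCc9ccccc9)c(OCc9ccccc9)c8)[C@@H](OCc9ccccc9)[C@@H]2c1c(OCc9ccccc9)cc(O)cc1OCc9ccccc9 | intermediate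
10 | 3,5-bis(benzyloxy)-4-(penta-O-benzylcatechin-4α-yl)phenyl N-isopropylcarbamate | c9ccccc9COc1cc(OCc9ccccc9)c2c(c1)O[C@H](c8ccc(OCc9ccccc9)c(OCc9ccccc9)c8)[C@@H](OCc9ccccc9)[C@@H]2c1c(OCc9ccccc9)cc(OC(=O)NC(C)C)cc1OCc9ccccc9 | intermediate
11 | N-(tert-butyldimethylsilyl) derivative of carbamate 10 (not isolated) | c9ccccc9COc1cc(OCc9ccccc9)c2c(c1)O[C@H](c8ccc(OCc9ccccc9)c(OCc9ccccc9)c8)[C@@H](OCc9ccccc9)[C@@H]2c1c(OCc9ccccc9)cc(OC(=O)N(C(C)C)[Si](C)(C)C(C)(C)C)cc1OCc9ccccc9 | intermediate
12 | N-(tert-butyldimethylsilyl)-2-(trimethylsilyl) carbamate (not isolated) | c9ccccc9COc1cc(OCc9ccccc9)c2c(c1)O[C@H](c8ccc(OCc9ccccc9)c(OCc9ccccc9)c8)[C@@H](OCc9ccccc9)[C@@H]2c1c(OCc9ccccc9)c([Si](C)(C)C)c(OC(=O)N(C(C)C)[Si](C)(C)C(C)(C)C)cc1OCc9ccccc9 | intermediate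
13 | 3,5-bis(benzyloxy)-4-(penta-O-benzylcatechin-4α-yl)-2-(trimethylsilyl)phenyl N-isopropylcarbamate | c9ccccc9COc1cc(OCc9ccccc9)c2c(c1)O[C@H](c8ccc(OCc9ccccc9)c(OCc9ccccc9)c8)[C@@H](OCc9ccccc9)[C@@H]2c1c(OCc9ccccc9)c([Si](C)(C)C)c(OC(=O)NC(C)C)cc1OCc9ccccc9 | intermediate
14 | 3,5-bis(benzyloxy)-4-(penta-O-benzylcatechin-4α-yl)-2-(trimethylsilyl)phenol (not isolated) | c9ccccc9COc1cc(OCc9ccccc9)c2c(c1)O[C@H](c8ccc(OCc9ccccc9)c(OCc9ccccc9)c8)[C@@H](OCc9ccccc9)[C@@H]2c1c(OCc9ccccc9)c([Si](C)(C)C)c(O)cc1OCc9ccccc9 | intermediate
15 | 3,5-bis(benzyloxy)-4-(penta-O-benzylcatechin-4α-yl)-2-(trimethylsilyl)phenyl trifluoromethanesulfonate | c9ccccc9COc1cc(OCc9ccccc9)c2c(c1)O[C@H](c8ccc(OCc9ccccc9)c(OCc9ccccc9)c8)[C@@H](OCc9ccccc9)[C@@H]2c1c(OCc9ccccc9)c([Si](C)(C)C)c(OS(=O)(=O)C(F)(F)F)cc1OCc9ccccc9 | intermediate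
16 | (S)-4-benzyl-2-oxazolidinone | O=C1N[C@@H](Cc2ccccc2)CO1 | starting material
17 | benzyloxyacetyl chloride | O=C(Cl)COCc1ccccc1 | starting material
18 | (S)-4-benzyl-3-(benzyloxyacetyl)oxazolidin-2-one | O=C1OC[C@H](Cc2ccccc2)N1C(=O)COCc1ccccc1 | intermediate
19 | 3,4-bis(benzyloxy)benzaldehyde | O=Cc1ccc(OCc2ccccc2)c(OCc2ccccc2)c1 | starting material
20 | (Z)-dibutylboron enolate of 18 (not isolated) | O=C1OC[C@H](Cc2ccccc2)N1/C(OB(CCCC)CCCC)=C/OCc1ccccc1 | intermediate
21 | (S)-4-benzyl-3-[(2S,3R)-2-benzyloxy-3-[3,4-bis(benzyloxy)phenyl]-3-hydroxypropanoyl]oxazolidin-2-one | O=C1OC[C@H](Cc2ccccc2)N1C(=O)[C@@H](OCc9ccccc9)[C@H](O)c8ccc(OCc9ccccc9)c(OCc9ccccc9)c8 | intermediate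
22 | methyl (2S,3R)-2-benzyloxy-3-[3,4-bis(benzyloxy)phenyl]-3-hydroxypropanoate | COC(=O)[C@@H](OCc9ccccc9)[C@H](O)c8ccc(OCc9ccccc9)c(OCc9ccccc9)c8 | intermediate
23 | methyl (2S,3R)-2-benzyloxy-3-[3,4-bis(benzyloxy)phenyl]-3-(trimethylsilyloxy)propanoate | COC(=O)[C@@H](OCc9ccccc9)[C@H](O[Si](C)(C)C)c8ccc(OCc9ccccc9)c(OCc9ccccc9)c8 | intermediate
24 | aryne: 3,5-bis(benzyloxy)-4-(penta-O-benzylcatechin-4α-yl)-1,2-didehydrobenzene (not isolated) | c9ccccc9COc1cc(OCc9ccccc9)c2c(c1)O[C@H](c8ccc(OCc9ccccc9)c(OCc9ccccc9)c8)[C@@H](OCc9ccccc9)[C@@H]2C1=C(OCc9ccccc9)C#CC=C1OCc9ccccc9 | intermediate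
25 | penta-O-benzylcatechin-(4α→6)-[(2R,3S)-3,5,7,3',4'-pentakis(benzyloxy)-2,3-cis-flavan-4-one] | c9ccccc9COc1cc(OCc9ccccc9)c2c(c1)O[C@H](c8ccc(OCc9ccccc9)c(OCc9ccccc9)c8)[C@@H](OCc9ccccc9)[C@@H]2c1c(OCc9ccccc9)cc2c(c1OCc9ccccc9)C(=O)[C@@H](OCc9ccccc9)[C@@H](c8ccc(OCc9ccccc9)c(OCc9ccccc9)c8)O2 | intermediate
26 | penta-O-benzylcatechin-(4α→6)-[3,5,7,3',4'-pentakis(benzyloxy)-2,3-cis-3,4-cis-flavan-4-ol] | c9ccccc9COc1cc(OCc9ccccc9)c2c(c1)O[C@H](c8ccc(OCc9ccccc9)c(OCc9ccccc9)c8)[C@@H](OCc9ccccc9)[C@@H]2c1c(OCc9ccccc9)cc2c(c1OCc9ccccc9)[C@@H](O)[C@@H](OCc9ccccc9)[C@@H](c8ccc(OCc9ccccc9)c(OCc9ccccc9)c8)O2 | intermediate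
27 | (−)-epicatechin | O[C@@H]1Cc2c(O)cc(O)cc2O[C@@H]1c1ccc(O)c(O)c1 | starting material
28 | 5,7,3',4'-tetra-O-benzyl-(−)-epicatechin | c9ccccc9COc1cc(OCc9ccccc9)c2c(c1)O[C@H](c8ccc(OCc9ccccc9)c(OCc9ccccc9)c8)[C@H](O)C2 | intermediate
29 | (2R,3R,4S)-5,7,3',4'-tetrakis(benzyloxy)-4-(2-ethoxyethoxy)flavan-3-ol (4β ether) | c9ccccc9COc1cc(OCc9ccccc9)c2c(c1)O[C@H](c8ccc(OCc9ccccc9)c(OCc9ccccc9)c8)[C@H](O)[C@H]2OCCOCC | intermediate
30 | 5,7,3',4'-tetra-O-benzylepicatechin-(4β→8)-5,7,3',4'-tetra-O-benzylepicatechin | c9ccccc9COc1cc(OCc9ccccc9)c3c(c1)O[C@H](c8ccc(OCc9ccccc9)c(OCc9ccccc9)c8)[C@H](O)[C@H]3c1c(OCc9ccccc9)cc(OCc9ccccc9)c3c1O[C@H](c8ccc(OCc9ccccc9)c(OCc9ccccc9)c8)[C@H](O)C3 | intermediate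
31 | octadeca-O-benzyl tetramer | c9ccccc9COc1cc(OCc9ccccc9)c2c(c1)O[C@H](c8ccc(OCc9ccccc9)c(OCc9ccccc9)c8)[C@@H](OCc9ccccc9)[C@@H]2c1c(OCc9ccccc9)cc2c(c1OCc9ccccc9)[C@H](c1c(OCc9ccccc9)cc(OCc9ccccc9)c3c1O[C@H](c8ccc(OCc9ccccc9)c(OCc9ccccc9)c8)[C@H](O)[C@H]3c1c(OCc9ccccc9)cc(OCc9ccccc9)c3c1O[C@H](c8ccc(OCc9ccccc9)c(OCc9ccccc9)c8)[C@H](O)C3)[C@@H](OCc9ccccc9)[C@@H](c8ccc(OCc9ccccc9)c(OCc9ccccc9)c8)O2 | intermediate
32 | CNP0228086.1 | Oc1cc(O)c2c(c1)O[C@H](c1ccc(O)c(O)c1)[C@@H](O)[C@@H]2c1c(O)cc2c(c1O)[C@H](c1c(O)cc(O)c3c1O[C@H](c1ccc(O)c(O)c1)[C@H](O)[C@H]3c1c(O)cc(O)c3c1O[C@H](c1ccc(O)c(O)c1)[C@H](O)C3)[C@@H](O)[C@@H](c1ccc(O)c(O)c1)O2 | target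

## Step count and risks

Total step count: 21. Longest linear sequence: 14 (steps 1 to 10, then 15, 16, 20 and 21). Steps 11 to 14 and steps 17 to 19 are convergent branches.

**Step 15 (key step, proposed new method).**
- What may go wrong: proton transfer to the aryl anion may outrun acyl capture. The proton can come from C3–H of the tethered ester through a six-membered transition state or from the medium; the result is the open aryl ether or, by way of the ester enolate, β-elimination of the aryloxide. The free alkoxide may undergo retro-aldol cleavage before it meets the aryne. The cis ketone may epimerise at C3 or open at O1–C2 if base accumulates.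
- Fallback (known chemistry): the annulation is abandoned and the catechin-(4α→6)-epicatechin unit is built by bromine-capped cation capture with orthogonal C4 activation. The fallback sets out from 4, 29 and 30 and rejoins the route at 32. Ether 29 is brominated at C8 with N-bromosuccinimide at low temperature to give the 8-bromo ether F1. Exchange of the alkoxy group for 2,6-dimethylbenzenethiol under BF3·OEt2 gives the 8-bromo thioether F2. The cation from 4 (BF3·OEt2, −78 °C, where the C–S bond is inert) can attack only the free C6 of F2, trans to the C3 benzyloxy group of unit 1, and gives the bromo dimer thioether F3. Activation of the C–S bond of F3 with iodine and Ag2O in the presence of excess 30 gives the bromo tetramer F4. Hydrogenolysis over Pd(OH)2/C with Et3N removes the benzyl groups and the bromine and gives 32.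

**Step 20.**
- What may go wrong: oligomerisation. The cation from 26 can be captured by its own kind (free C8 of unit 2, C6 and C8 of unit 1) or by C6 positions of 30, and the acid can cut interflavan bonds already present.
- Fallback: the lower half is added one unit at a time with a sulfur-masked C4, so that each cation meets a cheap monomer in large excess. The fallback sets out from 26, 29 and 28 and rejoins the route at 31. Ether 29 and 2,6-dimethylbenzenethiol with BF3·OEt2 give the monomer thioether F5. Ionisation of 26 with TMSOTf in the presence of excess F5 (attack at its C8, the C–S bond being inert to the hard acid) gives the trimer thioether F6. Activation of F6 with iodine and Ag2O in the presence of excess 28 gives 31.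

**Step 9.**
- What may go wrong: metalation at the wrong place. Possible sites are C4–H of unit 1 (followed by β-elimination of the 3-benzyloxy group), C6 or C8 of ring A of unit 1 (each between two ether oxygens), and benzylic C–H bonds (followed by Wittig rearrangement).
- Fallback: directed deprotonation is replaced by halogen–metal exchange, which is faster than any of these processes. The fallback sets out from 9 and rejoins the route at 15 by way of 14. Phenol 9 is brominated ortho to the hydroxyl with N-bromosuccinimide and catalytic i-Pr2NH at −78 °C, conditions selective for a free phenol over aryl ethers, to give the bromophenol F7. Hexamethyldisilazane gives the bromoaryl silyl ether F8. n-BuLi at −78 °C effects bromine–lithium exchange and the 1,3 O→C silyl shift (retro-Brook rearrangement) to the lithium salt of 14, which is triflated with PhNTf2 to 15.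

**Step 5.**
- What may go wrong: incomplete site selection between the para hydroxyl and the two ortho hydroxyls, giving positional isomers and bis-silyl ethers that are hard to separate.
- Fallback: the oxygens are differentiated before the C–C bond is made. The fallback sets out from 4 and 5 and rejoins the route at 7. Phloroglucinol 5 is monosilylated with one equivalent of TIPSCl and the mono(triisopropylsilyl) ether F9 is separated from di- and trisilyl ethers. F9 replaces 5 in the capture of the cation from 4 (BF3·OEt2). Attack at the carbon between the two free hydroxyls, remote from the bulky silyl ether, gives 7 directly.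

## Further compounds

F1 | step 15 | 8-bromo-5,7,3',4'-tetrakis(benzyloxy)-4β-(2-ethoxyethoxy)epicatechin | c9ccccc9COc1cc(OCc9ccccc9)c2c(c1Br)O[C@H](c8ccc(OCc9ccccc9)c(OCc9ccccc9)c8)[C@H](O)[C@H]2OCCOCC
F2 | step 15 | 8-bromo-5,7,3',4'-tetrakis(benzyloxy)-4β-(2,6-dimethylphenylthio)epicatechin | c9ccccc9COc1cc(OCc9ccccc9)c2c(c1Br)O[C@H](c8ccc(OCc9ccccc9)c(OCc9ccccc9)c8)[C@H](O)[C@H]2Sc7c(C)cccc7C
F3 | step 15 | penta-O-benzylcatechin-(4α→6)-[8-bromo-5,7,3',4'-tetra-O-benzyl-4β-(2,6-dimethylphenylthio)epicatechin] | c9ccccc9COc1cc(OCc9ccccc9)c2c(c1)O[C@H](c8ccc(OCc9ccccc9)c(OCc9ccccc9)c8)[C@@H](OCc9ccccc9)[C@@H]2c1c(OCc9ccccc9)c(Br)c2c(c1OCc9ccccc9)[C@H](Sc7c(C)cccc7C)[C@@H](O)[C@@H](c8ccc(OCc9ccccc9)c(OCc9ccccc9)c8)O2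
F4 | step 15 | heptadeca-O-benzyl tetramer with bromine at C8 of unit 2 and free 3-OH on units 2, 3 and 4 | c9ccccc9COc1cc(OCc9ccccc9)c2c(c1)O[C@H](c8ccc(OCc9ccccc9)c(OCc9ccccc9)c8)[C@@H](OCc9ccccc9)[C@@H]2c1c(OCc9ccccc9)c(Br)c2c(c1OCc9ccccc9)[C@H](c1c(OCc9ccccc9)cc(OCc9ccccc9)c3c1O[C@H](c8ccc(OCc9ccccc9)c(OCc9ccccc9)c8)[C@H](O)[C@H]3c1c(OCc9ccccc9)cc(OCc9ccccc9)c3c1O[C@H](c8ccc(OCc9ccccc9)c(OCc9ccccc9)c8)[C@H](O)C3)[C@@H](O)[C@@H](c8ccc(OCc9ccccc9)c(OCc9ccccc9)c8)O2
F5 | step 20 | 5,7,3',4'-tetrakis(benzyloxy)-4β-(2,6-dimethylphenylthio)epicatechin | c9ccccc9COc1cc(OCc9ccccc9)c2c(c1)O[C@H](c8ccc(OCc9ccccc9)c(OCc9ccccc9)c8)[C@H](O)[C@H]2Sc7c(C)cccc7C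
F6 | step 20 | penta-O-benzylcatechin-(4α→6)-(penta-O-benzylepicatechin)-(4β→8)-[5,7,3',4'-tetra-O-benzyl-4β-(2,6-dimethylphenylthio)epicatechin] | c9ccccc9COc1cc(OCc9ccccc9)c2c(c1)O[C@H](c8ccc(OCc9ccccc9)c(OCc9ccccc9)c8)[C@@H](OCc9ccccc9)[C@@H]2c1c(OCc9ccccc9)cc2c(c1OCc9ccccc9)[C@H](c1c(OCc9ccccc9)cc(OCc9ccccc9)c3c1O[C@H](c8ccc(OCc9ccccc9)c(OCc9ccccc9)c8)[C@H](O)[C@H]3Sc7c(C)cccc7C)[C@@H](OCc9ccccc9)[C@@H](c8ccc(OCc9ccccc9)c(OCc9ccccc9)c8)O2
F7 | step 9 | 3,5-bis(benzyloxy)-2-bromo-4-(penta-O-benzylcatechin-4α-yl)phenol | c9ccccc9COc1cc(OCc9ccccc9)c2c(c1)O[C@H](c8ccc(OCc9ccccc9)c(OCc9ccccc9)c8)[C@@H](OCc9ccccc9)[C@@H]2c1c(OCc9ccccc9)c(Br)c(O)cc1OCc9ccccc9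
F8 | step 9 | trimethylsilyl ether of bromophenol F7 | c9ccccc9COc1cc(OCc9ccccc9)c2c(c1)O[C@H](c8ccc(OCc9ccccc9)c(OCc9ccccc9)c8)[C@@H](OCc9ccccc9)[C@@H]2c1c(OCc9ccccc9)c(Br)c(O[Si](C)(C)C)cc1OCc9ccccc9
F9 | step 5 | 5-(triisopropylsilyloxy)benzene-1,3-diol | Oc1cc(O)cc(O[Si](C(C)C)(C(C)C)C(C)C)c1
A1 | alternative 1 | octa-O-benzyl epicatechin-(4β→8)-epicatechin with free 3-hydroxyls (identical with 30) | c9ccccc9COc1cc(OCc9ccccc9)c3c(c1)O[C@H](c8ccc(OCc9ccccc9)c(OCc9ccccc9)c8)[C@H](O)[C@H]3c1c(OCc9ccccc9)cc(OCc9ccccc9)c3c1O[C@H](c8ccc(OCc9ccccc9)c(OCc9ccccc9)c8)[C@H](O)C3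
A2 | alternative 2 | benzylated tetramer with unit 2 as 3,4-trans-3-benzyloxy-dihydrocoumarin (ring B of unit 2 absent) | c4ccccc4COc1cc(OCc4ccccc4)c2c(c1)O[C@H](c1ccc(OCc4ccccc4)c(OCc4ccccc4)c1)[C@@H](OCc4ccccc4)[C@@H]2c1c(OCc4ccccc4)cc2c(c1OCc4ccccc4)[C@H](c1c(OCc4ccccc4)cc(OCc4ccccc4)c3c1O[C@H](c1ccc(OCc4ccccc4)c(OCc4ccccc4)c1)[C@H](OCc4ccccc4)[C@H]3c1c(OCc4ccccc4)cc(OCc4ccccc4)c3c1O[C@H](c1ccc(OCc4ccccc4)c(OCc4ccccc4)c1)[C@H](OCc4ccccc4)C3)[C@@H](OCc4ccccc4)C(=O)O2
A3 | alternative 3 | benzylated epicatechin-(4β→8)-epicatechin with free 3-OH on unit 3 and 3-O-benzyl on unit 4 | c4ccccc4COc1cc(OCc4ccccc4)c3c(c1)O[C@H](c1ccc(OCc4ccccc4)c(OCc4ccccc4)c1)[C@H](O)[C@H]3c1c(OCc4ccccc4)cc(OCc4ccccc4)c3c1O[C@H](c1ccc(OCc4ccccc4)c(OCc4ccccc4)c1)[C@H](OCc4ccccc4)C3
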